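## Plan

- **Cuts (retrosynthetic order):** the O5–CH3 bond last of all; then O1–C2 of ring C; then C4–C4a (aryl ketone), C2–C1' (ring B to the three-carbon chain) and C8–CH2 (prenyl).
- **Enabling feature:** C2 is benzylic and para to the free 4'-OH of guaiacyl ring B, so it is the exocyclic carbon of a latent para-quinone methide. The C8a hydroxyl of ring A can reach it through the six-membered ring C, so oxidising ring B lets O1 close that ring.
- **Forward order:** ring A (MOM ether of 3,5-dimethoxyphenol, ortho-lithiation, prenylation) and the ring B lactate unit (Grignard reagent of protected 4-bromoguaiacol plus methyl (R)-glycidate, then Weinreb amide) are joined at C4–C4a. Unmasking, anodic closure of ring C and O5-demethylation follow.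
- **Stereochemistry:** C3 is bought with methyl (R)-glycidate and is not touched afterwards; C2 is set in the ring closure, trans to C3.
- **Remark on the blocking group:** O5 is carried as a methyl ether, not an acetal. OMOM is then the only strong director on ring A and the C8a hydroxyl the only phenol able to cyclise; the methyl group is removed last by chelation-controlled cleavage.

Key step: step 9

## Route

Step 1
Reactants: 1 3,5-dimethoxyphenol
Product: 2 1,3-dimethoxy-5-(methoxymethoxy)benzene
Conditions: MOMCl, iPr2NEt, CH2Cl2, 0 °C → rt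
Reagents that add atoms: chloromethyl methyl ether (MOMCl), COCCl
Why: MOM protection of a phenol (O-alkylation with an α-chloro ether) installs the acetal that is to direct both later metalations of ring A; no stereocentre is involved.

Step 2
Reactants: 2 1,3-dimethoxy-5-(methoxymethoxy)benzene; 3 prenyl bromide (1-bromo-3-methylbut-2-ene)
Product: 5 1,5-dimethoxy-3-(methoxymethoxy)-2-(3-methylbut-2-en-1-yl)benzene, via aryllithium 4 (not isolated)
Conditions: n-BuLi, THF, 0 °C; then CuI (10 mol %), 3, −78 °C → rt
Reagents that add atoms: none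
Why: Directed ortho-metalation followed by copper-catalysed allylic substitution: the MOM acetal outranks methoxy as a director, so lithiation should occur at one of the two equivalent carbons between OMOM and OMe, and the aryl nucleophile attacks the primary carbon of prenyl bromide (SN2) to give the linear prenyl group.

Step 3
Reactants: 6 4-bromo-2-methoxyphenol
Product: 7 4-bromo-2-methoxy-1-(methoxymethoxy)benzene
Conditions: MOMCl, iPr2NEt, CH2Cl2, 0 °C → rt
Reagents that add atoms: chloromethyl methyl ether (MOMCl), COCCl
Why: MOM protection of the guaiacol hydroxyl, so that the aryl bromide can be converted into a Grignard reagent.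

Step 4
Reactants: 7 4-bromo-2-methoxy-1-(methoxymethoxy)benzene; 8 methyl (2R)-oxirane-2-carboxylate (methyl (R)-glycidate)
Product: 10 methyl (2R)-2-hydroxy-3-[3-methoxy-4-(methoxymethoxy)phenyl]propanoate, via arylmagnesium bromide 9 (not isolated)
Conditions: Mg, THF, 40 °C; then CuI (10 mol %), 8, THF, −40 → −20 °C
Reagents that add atoms: none
Why: Copper-catalysed ring opening of a glycidic ester by an aryl Grignard reagent, which attacks the unsubstituted epoxide carbon faster than the ester at low temperature; the (R) centre (the future C3) is not part of the reaction and comes from the chiral pool.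

Step 5
Reactants: 10 methyl (2R)-2-hydroxy-3-[3-methoxy-4-(methoxymethoxy)phenyl]propanoate
Product: 11 methyl (2R)-2-[(tert-butyldimethylsilyl)oxy]-3-[3-methoxy-4-(methoxymethoxy)phenyl]propanoate
Conditions: TBSCl, imidazole, DMF, rt
Reagents that add atoms: tert-butyldimethylsilyl chloride (TBSCl), CC(C)(C)[Si](C)(C)Cl
Why: Silyl ether formation at the secondary alcohol gives an α-silyloxy ester that tolerates the organometallic steps; the stereocentre is unaffected.

Step 6
Reactants: 11 methyl (2R)-2-[(tert-butyldimethylsilyl)oxy]-3-[3-methoxy-4-(methoxymethoxy)phenyl]propanoate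
Product: 12 (2R)-2-[(tert-butyldimethylsilyl)oxy]-N-methoxy-3-[3-methoxy-4-(methoxymethoxy)phenyl]-N-methylpropanamide
Conditions: MeNH(OMe)·HCl, iPrMgCl, THF, −20 → 0 °C
Reagents that add atoms: N,O-dimethylhydroxylamine hydrochloride, CNOC.Cl
Why: Weinreb amide formation by aminolysis of the ester with the chloromagnesium amide made in the flask, a method known to leave α-silyloxy stereocentres unchanged.

Step 7
Reactants: 5 1,5-dimethoxy-3-(methoxymethoxy)-2-(3-methylbut-2-en-1-yl)benzene; 12 (2R)-2-[(tert-butyldimethylsilyl)oxy]-N-methoxy-3-[3-methoxy-4-(methoxymethoxy)phenyl]-N-methylpropanamide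
Product: 15 (2R)-2-[(tert-butyldimethylsilyl)oxy]-1-[4,6-dimethoxy-2-(methoxymethoxy)-3-(3-methylbut-2-en-1-yl)phenyl]-3-[3-methoxy-4-(methoxymethoxy)phenyl]propan-1-one, via aryllithium 13 (not isolated), via lithium hemiaminal 14 (not isolated)
Conditions: n-BuLi, THF, −20 → 0 °C; then 12, −78 → 0 °C; aqueous work-up
Reagents that add atoms: none
Why: Directed ortho-metalation at the only remaining carbon ortho to the OMOM group (also flanked by OMe) and Weinreb ketone synthesis: chelated adduct 14 does not collapse before work-up, so no second addition occurs and the α-silyloxy centre is never exposed to base as a ketone.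

Step 8
Reactants: 15 (2R)-2-[(tert-butyldimethylsilyl)oxy]-1-[4,6-dimethoxy-2-(methoxymethoxy)-3-(3-methylbut-2-en-1-yl)phenyl]-3-[3-methoxy-4-(methoxymethoxy)phenyl]propan-1-one
Product: 16 (2R)-2-hydroxy-1-[2-hydroxy-4,6-dimethoxy-3-(3-methylbut-2-en-1-yl)phenyl]-3-(4-hydroxy-3-methoxyphenyl)propan-1-one
Conditions: HCl (1.25 M in MeOH), rt
Reagents that add atoms: none
Why: Acid-catalysed methanolysis removes both aryl MOM acetals and the secondary silyl ether in one operation, conditions routinely used beside ortho-prenyl phenols; the aryl methyl ethers, the alkene and the α-hydroxy ketone stereocentre should be stable.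

Step 9
Reactants: 16 (2R)-2-hydroxy-1-[2-hydroxy-4,6-dimethoxy-3-(3-methylbut-2-en-1-yl)phenyl]-3-(4-hydroxy-3-methoxyphenyl)propan-1-one
Product: 18 (2R,3R)-3-hydroxy-2-(4-hydroxy-3-methoxyphenyl)-5,7-dimethoxy-8-(3-methylbut-2-en-1-yl)-2,3-dihydro-4H-chromen-4-one, via quinone methide 17 (not isolated)
Conditions: graphite anode, Pt cathode, undivided cell, Bu4NBF4 (0.1 M), MeCN/HFIP (4:1), 5 mM, potential held at the first anodic wave of 16, 2.0–2.2 F/mol, rt
Reagents that add atoms: none
Why: Proposed new method: two-electron anodic oxidation of the ring B guaiacol of 16, with loss of the phenolic proton and one benzylic proton, should give para-quinone methide 17, and the C8a hydroxyl then adds to its exocyclic carbon in a 1,6-conjugate addition that rearomatises ring B and forms O1–C2. The closest known reaction type is the anodic or chemical (DDQ, Ag2O) oxidation of 4-alkylphenols to para-quinone methides that are captured by alcohols or phenols, here made intramolecular in the manner of the oxa-Michael closure of 2'-hydroxychalcones. Ring C closes in the 6-exo-trig mode. The new C2 centre is controlled by the existing (R)-carbinol carbon C3: a chair-like closure with aryl and hydroxyl both equatorial leads to the trans (2R,3R) product, and because the free 4'-hydroxyl can reopen the O1–C2 bond the same isomer is also the thermodynamic one. The step needs oxidation of ring B only, closure through the C8a oxygen only and retention at C3; these are secured by the lower oxidation potential of the guaiacol compared with the acyl-deactivated, hydrogen-bonded ring A phenol and the prenyl alkene under charge-limited electrolysis, by the methyl group on O5, and by the non-basic, hydrogen-bond-donating HFIP medium, which should speed the addition and disfavour loss of the C3 proton from 17.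

Step 10
Reactants: 18 (2R,3R)-3-hydroxy-2-(4-hydroxy-3-methoxyphenyl)-5,7-dimethoxy-8-(3-methylbut-2-en-1-yl)-2,3-dihydro-4H-chromen-4-one
Product: 19 (2R,3R)-3,5-dihydroxy-2-(4-hydroxy-3-methoxyphenyl)-7-methoxy-8-(3-methylbut-2-en-1-yl)-2,3-dihydro-4H-chromen-4-one
Conditions: MgI2·OEt2 (excess), THF, 60 °C; aqueous work-up
Reagents that add atoms: none
Why: Chelation-controlled ether cleavage: Mg binds the C4 carbonyl and O5 and iodide removes only that methyl group by SN2, a reagent known to demethylate 8-prenyl-5-methoxyflavanones without harming the prenyl group; the 7- and 3'-methyl ethers have no carbonyl to chelate and the two stereocentres are not involved.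

## Compound list

1 | 3,5-dimethoxyphenol | COc1cc(O)cc(OC)c1 | starting material
2 | 1,3-dimethoxy-5-(methoxymethoxy)benzene | COCOc1cc(OC)cc(OC)c1 | intermediate
3 | prenyl bromide (1-bromo-3-methylbut-2-ene) | CC(C)=CCBr | starting material
4 | [2,4-dimethoxy-6-(methoxymethoxy)phenyl]lithium | [Li]c1c(OC)cc(OC)cc1OCOC | intermediate
5 | 1,5-dimethoxy-3-(methoxymethoxy)-2-(3-methylbut-2-en-1-yl)benzene | COCOc1cc(OC)cc(OC)c1CC=C(C)C | intermediate
6 | 4-bromo-2-methoxyphenol | COc1cc(Br)ccc1O | starting material
7 | 4-bromo-2-methoxy-1-(methoxymethoxy)benzene | COCOc1ccc(Br)cc1OC | intermediate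
8 | methyl (2R)-oxirane-2-carboxylate (methyl (R)-glycidate) | COC(=O)[C@H]1CO1 | starting material
9 | [3-methoxy-4-(methoxymethoxy)phenyl]magnesium bromide | COCOc1ccc([Mg]Br)cc1OC | intermediate
10 | methyl (2R)-2-hydroxy-3-[3-methoxy-4-(methoxymethoxy)phenyl]propanoate | COC(=O)[C@H](O)Cc1ccc(OCOC)c(OC)c1 | intermediate
11 | methyl (2R)-2-[(tert-butyldimethylsilyl)oxy]-3-[3-methoxy-4-(methoxymethoxy)phenyl]propanoate | COC(=O)[C@H](O[Si](C)(C)C(C)(C)C)Cc1ccc(OCOC)c(OC)c1 | intermediate
12 | (2R)-2-[(tert-butyldimethylsilyl)oxy]-N-methoxy-3-[3-methoxy-4-(methoxymethoxy)phenyl]-N-methylpropanamide | CON(C)C(=O)[C@H](O[Si](C)(C)C(C)(C)C)Cc1ccc(OCOC)c(OC)c1 | intermediate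
13 | [4,6-dimethoxy-2-(methoxymethoxy)-3-(3-methylbut-2-en-1-yl)phenyl]lithium | [Li]c1c(OC)cc(OC)c(CC=C(C)C)c1OCOC | intermediate
14 | lithium hemiaminal formed from 13 and 12 (O-lithio N-methoxy-N-methyl adduct, (R) at the silyloxy carbon, new carbon undefined) | COCOc1ccc(C[C@@H](O[Si](C)(C)C(C)(C)C)C(O[Li])(N(C)OC)c2c(OC)cc(OC)c(CC=C(C)C)c2OCOC)cc1OC | intermediate
15 | (2R)-2-[(tert-butyldimethylsilyl)oxy]-1-[4,6-dimethoxy-2-(methoxymethoxy)-3-(3-methylbut-2-en-1-yl)phenyl]-3-[3-methoxy-4-(methoxymethoxy)phenyl]propan-1-one | COCOc1ccc(C[C@@H](O[Si](C)(C)C(C)(C)C)C(=O)c2c(OC)cc(OC)c(CC=C(C)C)c2OCOC)cc1OC | intermediate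
16 | (2R)-2-hydroxy-1-[2-hydroxy-4,6-dimethoxy-3-(3-methylbut-2-en-1-yl)phenyl]-3-(4-hydroxy-3-methoxyphenyl)propan-1-one | COc1cc(C[C@@H](O)C(=O)c2c(O)c(CC=C(C)C)c(OC)cc2OC)ccc1O | intermediate
17 | 4-{(2R)-2-hydroxy-3-[2-hydroxy-4,6-dimethoxy-3-(3-methylbut-2-en-1-yl)phenyl]-3-oxopropylidene}-2-methoxycyclohexa-2,5-dien-1-one (para-quinone methide, alkene geometry undefined) | COC1=CC(=C[C@@H](O)C(=O)c2c(O)c(CC=C(C)C)c(OC)cc2OC)C=CC1=O | intermediate
18 | (2R,3R)-3-hydroxy-2-(4-hydroxy-3-methoxyphenyl)-5,7-dimethoxy-8-(3-methylbut-2-en-1-yl)-2,3-dihydro-4H-chromen-4-one | COc1cc([C@H]2Oc3c(CC=C(C)C)c(OC)cc(OC)c3C(=O)[C@@H]2O)ccc1O | intermediate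
19 | (2R,3R)-3,5-dihydroxy-2-(4-hydroxy-3-methoxyphenyl)-7-methoxy-8-(3-methylbut-2-en-1-yl)-2,3-dihydro-4H-chromen-4-one | COc1cc([C@H]2Oc3c(CC=C(C)C)c(OC)cc(O)c3C(=O)[C@@H]2O)ccc1O | target

## Step count

Total: 10 steps. Longest linear sequence: 8 steps (from 6 through steps 3 to 10).

## Steps most likely to fail

**Step 9.** Three processes may defeat the closure: coupling of ring B phenoxyl radicals before the second electron is removed; tautomerisation of quinone methide 17 by loss of the C3 proton, which would erase the C3 stereocentre; and further oxidation of 18 at C2. The fallback replaces quinone methide capture by epoxide opening; it sets out from 5 and comes back at 18. Aryllithium 13, made from 5 as in step 7, would be acetylated with N-methoxy-N-methylacetamide to give the ring A acetophenone F1. Claisen–Schmidt condensation (KOH, EtOH) with O-MOM-vanillin F2 (from vanillin, MOMCl, iPr2NEt) would give the E-chalcone F3. Juliá–Colonna epoxidation (poly-L-leucine, urea–H2O2, DBU, THF) should give the (αR,βS)-epoxide F4. Methanolic HCl would then remove both MOM groups and let the C8a phenol open the epoxide at the benzylic carbon with inversion, the established entry to trans-dihydroflavonols, giving 18.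

**Step 7.** Deprotonation may occur at the benzylic–allylic CH2 of the prenyl group or between the two methoxy groups instead of next to OMOM, and the doubly ortho-substituted aryllithium may add slowly and enolise the amide instead. The fallback uses halogen–metal exchange on a regiodefined bromide in place of deprotonation; it sets out from 1 and comes back at 13. ortho-Bromination of 1 (NBS, cat. iPr2NH, CH2Cl2) would give 2-bromo-3,5-dimethoxyphenol F5, and O-allylation (allyl bromide, K2CO3, acetone) the allyl ether F6. Claisen rearrangement (N,N-diethylaniline, 190 °C) can go only to the one free ortho carbon and would give the allylphenol F7. MOM protection would give the MOM ether F8, and cross-metathesis with 2-methylbut-2-ene (second-generation Grubbs catalyst, CH2Cl2, 40 °C) the prenylated aryl bromide F9. Bromine–lithium exchange (n-BuLi, THF, −78 °C) is faster than any deprotonation and gives 13, which is treated with 12 as in step 7. This variant also avoids the regiochemical question of step 2.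

**Step 10.** The Lewis acid may open ring C at O1–C2, since the free 4'-hydroxyl makes C2 a latent quinone methide carbon, with loss of the trans relation or of enantiopurity; the guaiacyl methyl ether may also be cleaved through a magnesium phenoxide chelate. The fallback is a protect–cleave–release sequence that removes the free para-hydroxyl; it sets out from 18 and comes back at 19. Selective silylation of the phenol (TBSCl, imidazole, DMF, 0 °C) would give the 4'-O-silyl ether F10. Cleavage of the O5 methyl ether (MgI2·OEt2, THF, 60 °C) would then give the 5-hydroxy silyl ether F11, and HF·pyridine in THF would release 19.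

## Further compounds

F1 | step 9 | 1-[4,6-dimethoxy-2-(methoxymethoxy)-3-(3-methylbut-2-en-1-yl)phenyl]ethan-1-one | CC(=O)c1c(OC)cc(OC)c(CC=C(C)C)c1OCOC
F2 | step 9 | 3-methoxy-4-(methoxymethoxy)benzaldehyde | COCOc1ccc(C=O)cc1OC
F3 | step 9 | (2E)-1-[4,6-dimethoxy-2-(methoxymethoxy)-3-(3-methylbut-2-en-1-yl)phenyl]-3-[3-methoxy-4-(methoxymethoxy)phenyl]prop-2-en-1-one | COCOc1ccc(/C=C/C(=O)c2c(OC)cc(OC)c(CC=C(C)C)c2OCOC)cc1OC
F4 | step 9 | [4,6-dimethoxy-2-(methoxymethoxy)-3-(3-methylbut-2-en-1-yl)phenyl]{(2R,3S)-3-[3-methoxy-4-(methoxymethoxy)phenyl]oxiran-2-yl}methanone | COCOc1ccc([C@@H]2O[C@H]2C(=O)c2c(OC)cc(OC)c(CC=C(C)C)c2OCOC)cc1OC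
F5 | step 7 | 2-bromo-3,5-dimethoxyphenol | COc1cc(O)c(Br)c(OC)c1
F6 | step 7 | 2-bromo-1,5-dimethoxy-3-(prop-2-en-1-yloxy)benzene | C=CCOc1cc(OC)cc(OC)c1Br
F7 | step 7 | 2-bromo-3,5-dimethoxy-6-(prop-2-en-1-yl)phenol | C=CCc1c(O)c(Br)c(OC)cc1OC
F8 | step 7 | 2-bromo-1,5-dimethoxy-3-(methoxymethoxy)-4-(prop-2-en-1-yl)benzene | C=CCc1c(OCOC)c(Br)c(OC)cc1OC
F9 | step 7 | 2-bromo-1,5-dimethoxy-3-(methoxymethoxy)-4-(3-methylbut-2-en-1-yl)benzene | CC(C)=CCc1c(OCOC)c(Br)c(OC)cc1OC
F10 | step 10 | (2R,3R)-2-{4-[(tert-butyldimethylsilyl)oxy]-3-methoxyphenyl}-3-hydroxy-5,7-dimethoxy-8-(3-methylbut-2-en-1-yl)-2,3-dihydro-4H-chromen-4-one | COc1cc([C@H]2Oc3c(CC=C(C)C)c(OC)cc(OC)c3C(=O)[C@@H]2O)ccc1O[Si](C)(C)C(C)(C)C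
F11 | step 10 | (2R,3R)-2-{4-[(tert-butyldimethylsilyl)oxy]-3-methoxyphenyl}-3,5-dihydroxy-7-methoxy-8-(3-methylbut-2-en-1-yl)-2,3-dihydro-4H-chromen-4-one | COc1cc([C@H]2Oc3c(CC=C(C)C)c(OC)cc(O)c3C(=O)[C@@H]2O)ccc1O[Si](C)(C)C(C)(C)C
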